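**Plan**

1. The target is two (2S)-flavanones joined by a diaryl ether: unit 1 (benzo ring A, pyranone ring C, aryl ring B; 5-OH, 7-OMe) and unit 2 (benzo ring D, pyranone ring F, aryl ring E; 5,7-di-OH). The ether oxygen links C3' of ring B to C4' of ring E.
2. First cut: ring F at O1–C2 and C3–C4, with C4 taken back to a methyl ether. Ring F (O1–C2–C3–C4 fused to ring D) is the vinyl group of a ring E styrene (C2, C3) laid across the phenol oxygen (O1) and the formyl carbon (C4) of a ring D salicylaldehyde, so one oxa-[4+2] step builds it.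
3. Second cut: C2–C1' of unit 1 (chromone plus arylboronic acid). Third cut: the O–C4' bond of the diaryl ether (phenol plus vinylphenylboronic acid).
4. Forward: diaryl ether, then boronic acid; ring C closed as a chromone, then conjugate arylation to give unit 1 carrying the ring E styrene; the cycloaddition closes ring F; oxidation at C4 and debenzylation finish.
5. Stereochemistry: C2 of unit 1 comes from the chiral bisphosphine on rhodium, C2 of unit 2 from the chiral counter-anion of the acid in the cycloaddition; the C4 centre of the cycloadduct is erased on oxidation.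

Key step: step 7

Assumption: both chiral catalysts exist in either enantiomeric form; the sense of induction is taken from the closest models (cyclic enones for step 5, ortho-quinone methide cycloadditions for step 7), and the form that delivers 2S is the one meant.

**Route**

Step 1
Reactants: 1 2-(benzyloxy)-5-bromophenol; 2 (4-ethenylphenyl)boronic acid
Product: 3 1-(benzyloxy)-4-bromo-2-(4-ethenylphenoxy)benzene
Conditions: Cu(OAc)2 (1.5 equiv), pyridine, 4 Å MS, CH2Cl2, air, rt
Reagents that add atoms: none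
Why: Chan–Lam coupling, in which the copper phenoxide is arylated by the boronic acid at room temperature under air, conditions that leave the aryl bromide and the styrene untouched.

Step 2
Reactants: 3 1-(benzyloxy)-4-bromo-2-(4-ethenylphenoxy)benzene
Product: 6 [4-(benzyloxy)-3-(4-ethenylphenoxy)phenyl]boronic acid, via arylmagnesium bromide 4 (not isolated), via dimethyl arylboronate 5 (not isolated)
Conditions: Mg turnings, LiCl, THF, rt; B(OMe)3, −78 °C to rt; 1 M HCl
Reagents that add atoms: trimethyl borate COB(OC)OC; water O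
Why: Grignard formation by LiCl-assisted magnesium insertion followed by electrophilic borylation and hydrolysis is the standard way to vinyl-substituted arylboronic acids, since aryl Grignard reagents do not add to styrenes and the benzyl and diaryl ethers are inert.

Step 3
Reactants: 7 1-(2,6-dihydroxy-4-methoxyphenyl)ethan-1-one
Product: 8 1-[2-(benzyloxy)-6-hydroxy-4-methoxyphenyl]ethan-1-one
Conditions: BnBr (1.05 equiv), K2CO3, acetone, reflux
Reagents that add atoms: benzyl bromide BrCc1ccccc1
Why: Williamson ether synthesis, in which either of the two equivalent phenols is benzylated and the remaining one, hydrogen-bonded to the acetyl group, is too weakly nucleophilic for a second alkylation.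

Step 4
Reactants: 8 1-[2-(benzyloxy)-6-hydroxy-4-methoxyphenyl]ethan-1-one
Product: 10 5-(benzyloxy)-7-methoxy-4H-chromen-4-one, via enaminone 9 (not isolated)
Conditions: Me2NCH(OMe)2, toluene, 100 °C; then conc. HCl, CH2Cl2, 40 °C
Reagents that add atoms: N,N-dimethylformamide dimethyl acetal COC(OC)N(C)C
Why: Enaminone route to chromones, in which the methyl ketone condenses with the amide acetal and acid then promotes conjugate addition of the phenol and loss of dimethylamine, closing ring C by addition–elimination.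

Step 5
Reactants: 10 5-(benzyloxy)-7-methoxy-4H-chromen-4-one; 6 [4-(benzyloxy)-3-(4-ethenylphenoxy)phenyl]boronic acid
Product: 11 (2S)-5-(benzyloxy)-2-[4-(benzyloxy)-3-(4-ethenylphenoxy)phenyl]-7-methoxy-2,3-dihydro-4H-chromen-4-one
Conditions: [Rh(OH)(cod)]2 (2.5 mol%), (S)-MeO-F12-BIPHEP [(S)-2,2'-bis[bis(3,4,5-trifluorophenyl)phosphino]-6,6'-dimethoxybiphenyl] (5.5 mol%), 6 (1.5 equiv), toluene–H2O (10:1), 25–40 °C
Reagents that add atoms: none
Why: Hayashi–Miyaura rhodium-catalysed asymmetric 1,4-addition of an arylboronic acid to a chromone, a known entry to 2-aryl chromanones, in which the aryl–rhodium species inserts the C2=C3 bond on the enone face left open by the (S)-bisphosphine and so sets C2 as S, while the neutral base-free medium keeps the flavanone from opening to the chalcone.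

Step 6
Reactants: 12 2,4,6-trihydroxybenzaldehyde
Product: 13 4,6-bis(benzyloxy)-2-hydroxybenzaldehyde
Conditions: BnBr (2.1 equiv), K2CO3, DMF, 0 °C to rt
Reagents that add atoms: benzyl bromide BrCc1ccccc1
Why: Williamson ether synthesis, a known regioselective dibenzylation in which the 4-OH and one ortho-OH are alkylated while the last ortho-OH, chelated to the formyl group, stays free.

Step 7
Reactants: 13 4,6-bis(benzyloxy)-2-hydroxybenzaldehyde; 11 (2S)-5-(benzyloxy)-2-[4-(benzyloxy)-3-(4-ethenylphenoxy)phenyl]-7-methoxy-2,3-dihydro-4H-chromen-4-one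
Product: 16 (2S)-5-(benzyloxy)-2-{4-(benzyloxy)-3-[4-((2S)-5,7-bis(benzyloxy)-4-methoxy-3,4-dihydro-2H-chromen-2-yl)phenoxy]phenyl}-7-methoxy-2,3-dihydro-4H-chromen-4-one (either configuration at C4 of the new ring), via dimethyl acetal 14 (not isolated), via O-methyl oxocarbenium ion 15 (not isolated)
Conditions: 13 (1.3 equiv), HC(OMe)3 (2 equiv), chiral IDPi acid (imidodiphosphorimidate built from two 3,3'-diaryl-BINOL units, N-triflyl groups; 5 mol%, enantiomer giving 2S), CHCl3, −40 to −20 °C; Et3N quench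
Reagents that add atoms: trimethyl orthoformate COC(OC)OC
Why: Proposed new method: acid-catalysed exchange of 13 with HC(OMe)3 gives acetal 14, which the strong chiral acid ionises to the O-methyl oxocarbenium ion 15, an ortho-quinone methide equivalent that stays paired with the chiral imidodiphosphorimidate anion and hydrogen-bonded to it through its free phenol. The CH2 terminus of the electron-rich 4-aryloxystyrene of 11 attacks the carbenium carbon (C3–C4 bond) and the benzylic cation developing at C2 is captured by the phenol oxygen (O1–C2 bond), so ring F closes in one asynchronous inverse-electron-demand oxa-[4+2] cycloaddition, with the proton returned to the catalyst. The closest known reactions are the achiral acid-promoted three-component coupling of salicylaldehydes, orthoformates and styrenes to 2-aryl-4-alkoxychromans and chiral-phosphoric-acid-catalysed [4+2] cycloadditions of ortho-quinone methides with electron-rich alkenes. C2 is set by the chiral anion, which shields one face of the styrene within the confined ion pair, whereas C4 is left uncontrolled because it becomes a carbonyl carbon in step 8. The step needs the aryl group at C2 and reaction at the vinyl group only: the first follows from matched polarity (nucleophilic CH2 terminus, cation-stabilising aryloxyphenyl group, formyl carbon as the only electrophilic site), the second from the inertness of the aryl ketone, the ethers and the remote C2 centre of unit 1 towards a Brønsted acid at low temperature.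

Step 8
Reactants: 16 (2S)-5-(benzyloxy)-2-{4-(benzyloxy)-3-[4-((2S)-5,7-bis(benzyloxy)-4-methoxy-3,4-dihydro-2H-chromen-2-yl)phenoxy]phenyl}-7-methoxy-2,3-dihydro-4H-chromen-4-one
Product: 18 (2S)-5-(benzyloxy)-2-{4-(benzyloxy)-3-[4-((2S)-5,7-bis(benzyloxy)-4-oxo-3,4-dihydro-2H-chromen-2-yl)phenoxy]phenyl}-7-methoxy-2,3-dihydro-4H-chromen-4-one, via methyl hemiketal 17 (not isolated)
Conditions: DDQ (1.3 equiv), CH2Cl2–pH 7 aqueous buffer (18:1), 0 °C to rt
Reagents that add atoms: water O
Why: DDQ oxidation of an electron-rich benzylic ether, in which hydride is abstracted from C4 (benzylic to ring D and flanked by three ring oxygen donors and the methoxy group), water traps the cation and hemiketal 17 loses methanol, a mode of oxidation established at C4 of 5,7-dialkoxyflavans; unit 1 is deactivated by its ketone, and the new ketone stops further oxidation, so both epimers at C4 converge on one product.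

Step 9
Reactants: 18 (2S)-5-(benzyloxy)-2-{4-(benzyloxy)-3-[4-((2S)-5,7-bis(benzyloxy)-4-oxo-3,4-dihydro-2H-chromen-2-yl)phenoxy]phenyl}-7-methoxy-2,3-dihydro-4H-chromen-4-one
Product: 19 7-O-methyltetrahydroochnaflavone, (2S)-5-hydroxy-2-{4-hydroxy-3-[4-((2S)-5,7-dihydroxy-4-oxo-3,4-dihydro-2H-chromen-2-yl)phenoxy]phenyl}-7-methoxy-2,3-dihydro-4H-chromen-4-one
Conditions: H2 (1 atm), 10% Pd/C, EtOAc–MeOH, rt
Reagents that add atoms: none
Why: Catalytic hydrogenolysis of the four aryl benzyl ethers over Pd/C should be faster than cleavage of the ring C2–O1 benzylic bonds or reduction of the aryl ketones, and the neutral medium does not epimerise either C2 centre.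

**Compound list**

1 | 2-(benzyloxy)-5-bromophenol | Oc1cc(Br)ccc1OCc1ccccc1 | starting material
2 | (4-ethenylphenyl)boronic acid | C=Cc1ccc(B(O)O)cc1 | starting material
3 | 1-(benzyloxy)-4-bromo-2-(4-ethenylphenoxy)benzene | C=Cc1ccc(Oc2cc(Br)ccc2OCc2ccccc2)cc1 | intermediate
4 | [4-(benzyloxy)-3-(4-ethenylphenoxy)phenyl]magnesium bromide | C=Cc1ccc(Oc2cc([Mg]Br)ccc2OCc2ccccc2)cc1 | intermediate
5 | dimethyl [4-(benzyloxy)-3-(4-ethenylphenoxy)phenyl]boronate | C=Cc1ccc(Oc2cc(B(OC)OC)ccc2OCc2ccccc2)cc1 | intermediate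
6 | [4-(benzyloxy)-3-(4-ethenylphenoxy)phenyl]boronic acid | C=Cc1ccc(Oc2cc(B(O)O)ccc2OCc2ccccc2)cc1 | intermediate
7 | 1-(2,6-dihydroxy-4-methoxyphenyl)ethan-1-one | CC(=O)c1c(O)cc(OC)cc1O | starting material
8 | 1-[2-(benzyloxy)-6-hydroxy-4-methoxyphenyl]ethan-1-one | CC(=O)c1c(O)cc(OC)cc1OCc1ccccc1 | intermediate
9 | (E)-1-[2-(benzyloxy)-6-hydroxy-4-methoxyphenyl]-3-(dimethylamino)prop-2-en-1-one | CN(C)/C=C/C(=O)c1c(O)cc(OC)cc1OCc1ccccc1 | intermediate
10 | 5-(benzyloxy)-7-methoxy-4H-chromen-4-one | O=c1ccoc2cc(OC)cc(OCc3ccccc3)c12 | intermediate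
11 | (2S)-5-(benzyloxy)-2-[4-(benzyloxy)-3-(4-ethenylphenoxy)phenyl]-7-methoxy-2,3-dihydro-4H-chromen-4-one | C=Cc1ccc(Oc2cc([C@@H]3CC(=O)c4c(OCc5ccccc5)cc(OC)cc4O3)ccc2OCc2ccccc2)cc1 | intermediate
12 | 2,4,6-trihydroxybenzaldehyde | O=Cc1c(O)cc(O)cc1O | starting material
13 | 4,6-bis(benzyloxy)-2-hydroxybenzaldehyde | O=Cc1c(O)cc(OCc2ccccc2)cc1OCc1ccccc1 | intermediate
14 | 3,5-bis(benzyloxy)-2-(dimethoxymethyl)phenol | COC(OC)c1c(O)cc(OCc2ccccc2)cc1OCc1ccccc1 | intermediate
15 | O-methyl oxocarbenium ion, [2,4-bis(benzyloxy)-6-hydroxybenzylidene](methyl)oxonium, paired with the catalyst anion | C[O+]=Cc1c(O)cc(OCc2ccccc2)cc1OCc1ccccc1 | intermediate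
16 | (2S)-5-(benzyloxy)-2-{4-(benzyloxy)-3-[4-((2S)-5,7-bis(benzyloxy)-4-methoxy-3,4-dihydro-2H-chromen-2-yl)phenoxy]phenyl}-7-methoxy-2,3-dihydro-4H-chromen-4-one, either configuration at C4 of the new ring | COC1C[C@@H](c2ccc(Oc3cc([C@@H]4CC(=O)c5c(OCc6ccccc6)cc(OC)cc5O4)ccc3OCc3ccccc3)cc2)Oc2cc(OCc3ccccc3)cc(OCc3ccccc3)c21 | intermediate
17 | methyl hemiketal of 18 at C4 of unit 2 (4-hydroxy-4-methoxy) | COC1(O)C[C@@H](c2ccc(Oc3cc([C@@H]4CC(=O)c5c(OCc6ccccc6)cc(OC)cc5O4)ccc3OCc3ccccc3)cc2)Oc2cc(OCc3ccccc3)cc(OCc3ccccc3)c21 | intermediate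
18 | (2S)-5-(benzyloxy)-2-{4-(benzyloxy)-3-[4-((2S)-5,7-bis(benzyloxy)-4-oxo-3,4-dihydro-2H-chromen-2-yl)phenoxy]phenyl}-7-methoxy-2,3-dihydro-4H-chromen-4-one | O=C1C[C@@H](c2ccc(Oc3cc([C@@H]4CC(=O)c5c(OCc6ccccc6)cc(OC)cc5O4)ccc3OCc3ccccc3)cc2)Oc2cc(OCc3ccccc3)cc(OCc3ccccc3)c21 | intermediate
19 | 7-O-methyltetrahydroochnaflavone, (2S,2''S) | COc1cc(O)c2c(c1)O[C@H](c1ccc(O)c(Oc3ccc([C@@H]4CC(=O)c5c(O)cc(O)cc5O4)cc3)c1)CC2=O | target

**Step count**

Total: 9 steps. Longest linear sequence: 6 steps (1 → 3 → 6 → 11 → 16 → 18 → 19; the chromone branch 7 → 8 → 10 → 11 is equally long).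

**Steps most likely to fail**

Step 7. The donor-stabilised oxocarbenium ion may add too slowly to the styrene. The strong acid may oligomerise the styrene. The product may re-ionise at C4 and eliminate to a flavene. Facial discrimination by the anion may be insufficient. The fallback gives up the cycloaddition and makes unit 2 by the same conjugate arylation that serves unit 1, joining the two flavanones by a late diaryl ether coupling; it sets out from 1 and 10 and returns at 18. Palladium-catalysed borylation of 1 (B2(OH)4, Pd(OAc)2, XPhos, KOAc, EtOH, 80 °C) would give [4-(benzyloxy)-3-hydroxyphenyl]boronic acid F1. Its rhodium-catalysed addition to 10 under the conditions of step 5 would give the unit 1 phenol (2S)-5-(benzyloxy)-2-[4-(benzyloxy)-3-hydroxyphenyl]-7-methoxy-2,3-dihydro-4H-chromen-4-one F2. In parallel, commercial 5,7-dihydroxy-4H-chromen-4-one would be benzylated (BnBr, K2CO3, DMF, 70 °C) to 5,7-bis(benzyloxy)-4H-chromen-4-one F3. This would take up commercial (4-bromophenyl)boronic acid under the same rhodium catalysis to give (2S)-5,7-bis(benzyloxy)-2-(4-bromophenyl)-2,3-dihydro-4H-chromen-4-one F4. Borylation as above would give {4-[(2S)-5,7-bis(benzyloxy)-4-oxo-3,4-dihydro-2H-chromen-2-yl]phenyl}boronic acid F5. Chan–Lam coupling of F2 with F5 (Cu(OAc)2, pyridine, CH2Cl2, air, rt) would then give 18.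

Step 8. Hydride abstraction may compete at the C2 positions, the flavanones may be dehydrogenated towards flavones, or methanol may be lost to a flavene before oxidation. The fallback separates solvolysis from oxidation; it sets out from 16 and returns at 18. Mild aqueous acid (TsOH·H2O cat., THF–H2O, rt) would exchange the C4 methyl ether for a hydroxyl through the stabilised benzylic cation, giving the flavan-4-ol (2S)-5-(benzyloxy)-2-{4-(benzyloxy)-3-[4-((2S)-5,7-bis(benzyloxy)-4-hydroxy-3,4-dihydro-2H-chromen-2-yl)phenoxy]phenyl}-7-methoxy-2,3-dihydro-4H-chromen-4-one F6 as a mixture of C4 epimers. Dess–Martin periodinane (NaHCO3, CH2Cl2, rt) would oxidise F6 to 18.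

Step 5. The aryl–rhodium species may insert into the styrene, the electron-rich boronic acid may protodeboronate, the doubly donor-substituted chromone may react sluggishly, or facial control may be incomplete. The fallback builds unit 1 by the chalcone route and resolves it kinetically; it sets out from 8 and returns at 11. Commercial 4-(benzyloxy)-3-hydroxybenzaldehyde would be coupled with 2 as in step 1 to give 4-(benzyloxy)-3-(4-ethenylphenoxy)benzaldehyde F7. Claisen–Schmidt condensation with 8 (KOH, EtOH, rt) would give the 2'-hydroxychalcone (E)-1-[2-(benzyloxy)-6-hydroxy-4-methoxyphenyl]-3-[4-(benzyloxy)-3-(4-ethenylphenoxy)phenyl]prop-2-en-1-one F8. Cyclisation (NaOAc, EtOH, reflux) would give the racemic flavanone rac-5-(benzyloxy)-2-[4-(benzyloxy)-3-(4-ethenylphenoxy)phenyl]-7-methoxy-2,3-dihydro-4H-chromen-4-one F9. Asymmetric transfer hydrogenation with the enantiomer of RuCl(p-cymene)(TsDPEN) matched to the 2R ketone (HCO2H–Et3N, EtOAc, rt) would reduce that enantiomer to the cis-flavan-4-ol (2R,4R)-5-(benzyloxy)-2-[4-(benzyloxy)-3-(4-ethenylphenoxy)phenyl]-7-methoxy-3,4-dihydro-2H-chromen-4-ol F10. The unreduced ketone 11 would be separated by chromatography.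

**Further compounds**

F1 | step 7 | [4-(benzyloxy)-3-hydroxyphenyl]boronic acid | OB(O)c1ccc(OCc2ccccc2)c(O)c1
F2 | step 7 | (2S)-5-(benzyloxy)-2-[4-(benzyloxy)-3-hydroxyphenyl]-7-methoxy-2,3-dihydro-4H-chromen-4-one | COc1cc(OCc2ccccc2)c2c(c1)O[C@H](c1ccc(OCc3ccccc3)c(O)c1)CC2=O
F3 | step 7 | 5,7-bis(benzyloxy)-4H-chromen-4-one | O=c1ccoc2cc(OCc3ccccc3)cc(OCc3ccccc3)c12
F4 | step 7 | (2S)-5,7-bis(benzyloxy)-2-(4-bromophenyl)-2,3-dihydro-4H-chromen-4-one | O=C1C[C@@H](c2ccc(Br)cc2)Oc2cc(OCc3ccccc3)cc(OCc3ccccc3)c21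
F5 | step 7 | {4-[(2S)-5,7-bis(benzyloxy)-4-oxo-3,4-dihydro-2H-chromen-2-yl]phenyl}boronic acid | O=C1C[C@@H](c2ccc(B(O)O)cc2)Oc2cc(OCc3ccccc3)cc(OCc3ccccc3)c21
F6 | step 8 | (2S)-5-(benzyloxy)-2-{4-(benzyloxy)-3-[4-((2S)-5,7-bis(benzyloxy)-4-hydroxy-3,4-dihydro-2H-chromen-2-yl)phenoxy]phenyl}-7-methoxy-2,3-dihydro-4H-chromen-4-one, either configuration at C4 | OC1C[C@@H](c2ccc(Oc3cc([C@@H]4CC(=O)c5c(OCc6ccccc6)cc(OC)cc5O4)ccc3OCc3ccccc3)cc2)Oc2cc(OCc3ccccc3)cc(OCc3ccccc3)c21
F7 | step 5 | 4-(benzyloxy)-3-(4-ethenylphenoxy)benzaldehyde | C=Cc1ccc(Oc2cc(C=O)ccc2OCc2ccccc2)cc1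
F8 | step 5 | (E)-1-[2-(benzyloxy)-6-hydroxy-4-methoxyphenyl]-3-[4-(benzyloxy)-3-(4-ethenylphenoxy)phenyl]prop-2-en-1-one | C=Cc1ccc(Oc2cc(/C=C/C(=O)c3c(O)cc(OC)cc3OCc3ccccc3)ccc2OCc2ccccc2)cc1
F9 | step 5 | rac-5-(benzyloxy)-2-[4-(benzyloxy)-3-(4-ethenylphenoxy)phenyl]-7-methoxy-2,3-dihydro-4H-chromen-4-one | C=Cc1ccc(Oc2cc(C3CC(=O)c4c(OCc5ccccc5)cc(OC)cc4O3)ccc2OCc2ccccc2)cc1
F10 | step 5 | (2R,4R)-5-(benzyloxy)-2-[4-(benzyloxy)-3-(4-ethenylphenoxy)phenyl]-7-methoxy-3,4-dihydro-2H-chromen-4-ol | C=Cc1ccc(Oc2cc([C@H]3C[C@@H](O)c4c(OCc5ccccc5)cc(OC)cc4O3)ccc2OCc2ccccc2)cc1
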